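## Structural features

The target 18 is a single cyclohex-5-ene ring (C1–C6) with one exocyclic carbon, C7, attached as a benzoyloxymethyl group to the fully substituted carbinol C1. Four contiguous stereocentres C1–C4 all bear oxygen: the C1 and C2 hydroxyls are cis (both β), C2/C3 and C3/C4 are trans, so the C3 benzoate is α and the C4 hydroxyl β; the absolute configuration is (1S,2S,3R,4S). The C5=C6 alkene lies between C4 and C1, which makes the C4 hydroxyl secondary allylic and the C1 hydroxyl tertiary allylic. The fragile elements are the two benzoates next to free hydroxyls (acyl migration or loss under base), the allylic carbinols (ionisation under acid, assisted by neighbouring esters) and the tendency of any dienediol precursor to aromatise. The real difficulties are the absolute configuration of the quaternary carbinol C1, which cannot be corrected later, and the differentiation of five oxygens so that only O3 and O7 are acylated. The key step exploits the unit C7–C1(O)–C6, a 2-oxyacrylate, joined through C1–C2 and C5–C6 to the unit C2(O)–C3–C4–C5, a 1-oxybuta-1,3-diene; the cis C1–O/C2–O pair on adjacent ring carbons is the signature of a carbonyl-exo [4+2] closure of the six-membered ring.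

## Logic of the disconnections

18 to 16 (through 17): the ether C–O bond on O4 and the two acetal C–O bonds on O1 and O2 are cut. The three hydroxyls that end free must stay distinct from the two acylated ones until the last operation, and a benzyl-type ether plus a cyclic acetal fall to one reagent class. Nothing is gained in skeleton, but the target becomes a fully differentiated intermediate. The forward step needs acid that cleaves both groups without ionising the allylic carbinols or moving a benzoate.

16 to 15: the O3–acyl bond is cut. The second benzoate is placed on the only free hydroxyl, so regiochemistry is no longer an issue. The forward step is an acylation of a hindered secondary alcohol that must not trigger acyl migration.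

15 to 14: the C4–O ether bond is cut and O3 is reconnected to C4 as an oxirane. A trans C3/C4 pair with two different oxygen substituents is what anti opening of an epoxide at its allylic carbon gives. Two stereocentres collapse to one cis-epoxide and the two oxygens arise already different. The forward step needs attack at C4 only, with inversion, and no conjugate opening at C6.

14 to 13: the C3–O and C4–O bonds of the oxirane are cut. This removes two stereocentres and leaves a diene whose only stereocentres are C1 and C2. The forward step needs the C3=C4 alkene to react in preference to C5=C6, and on the α face.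

13 to 11 (through 12) to 10: the C5=C6 unsaturation is taken back to a C3,C4-dibromide (C3–Br and C4–Br cut) and then to the simple C3=C4 alkene. The cycloaddition can deliver only one ring alkene, so the second has to come from an adjustment of oxidation level. The intermediate becomes an ordinary cyclohexene. The forward eliminations must end at the 3,5-diene and not run toward C2.

10 to 9 to 8: the acetal C–O bonds on O1/O2 are cut, then the O7–acyl bond. The C7 benzoate is a target feature and is installed first so that the acetal can only span O1 and O2. The result is a plain triol. The forward acylation must be selective for the primary hydroxyl.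

8 to 7: C7 is returned to the carboxyl oxidation level, O1 and the carboxyl are tied through an acetal carbon, and O2 is re-acylated. This reveals the masked α-hydroxy acid that the cycloaddition produces. The forward step is an exhaustive hydride reduction that also removes the auxiliary and the acetate.

7 to 5 and 6: the C1–C2 and C5–C6 bonds are cut. The ring, the quaternary carbinol and C2 then arise from two small pieces, with chirality supplied by a removable acetal. The forward step must be ortho-regioselective, carbonyl-exo, and anti to the tert-butyl group.

5 to 4 to 3 to 1 and 2: the exocyclic alkene is taken back to C–Br and then to the methyl group, and the two acetal C–O bonds are cut. The dienophile is dehydro-1 in acetal form. The forward sequence needs the cis acetal in diastereomerically pure form, because that purity becomes the enantiomeric purity of the route.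

## Other disconnections considered

Alternative 1: The cut is at C1–O and C6–O, so that all seven carbons trace back to benzoic acid A1. The forward key step would be a whole-cell arene ipso,ortho-cis-dihydroxylation of A1 with air, giving (1S,2R)-1,2-dihydroxycyclohexa-3,5-diene-1-carboxylic acid A2 without any ring closure.
- In its favour: one operation on a commodity arene would deliver the complete skeleton, the quaternary carbinol C1 under enzymatic enantiocontrol, and both ring alkenes (C2=C3, C4=C5) for later oxygenation.
- Against it here: for the enantiomer 18, the hydroxylated ortho carbon of A2 has to be read as C6, because reading it as C2 leads to the mirror-image series. C6 is olefinic in 18, so this oxygen would have to be moved suprafacially to C4 or removed. C2=C3 would need trans-dioxygenation with the acyl group ending on O3. The carboxyl would have to be reduced on an acid-sensitive dienediol that aromatises easily, and a fermentation with a specialised strain is required.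
- Structure: A2 and 7 both contain C1–C7 and the C1 carbinol, but 7 carries its second oxygen on C2, where 18 needs it.
- Mechanism: the enzyme needs no auxiliary and wastes no atoms, which is better than the acetal-controlled cycloaddition. It leaves a stereospecific allylic transposition for which the chosen plan has no counterpart.
- Step economy: an enantiopure carbocycle in one step against four, and possibly a shorter route overall. On both counts the alternative is the equal or the better, at the price of biological infrastructure and a less predictable middle part.

Alternative 2: The cut is at C1–O and C4–O, back to the conjugated diene [(5R,6R)-5-(benzoyloxy)-6-hydroxycyclohexa-1,3-dien-1-yl]methyl benzoate A3. The forward key step would be a dye-sensitised photooxygenation, a hetero-[4+2] addition across the diene termini, giving the endoperoxide [8-(benzoyloxy)-7-hydroxy-2,3-dioxabicyclo[2.2.2]oct-5-en-1-yl]methyl benzoate A4 with the alkene shifted to C5=C6. Mild reduction of the O–O bond of A4 would give 18 directly.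
- In its favour: one pericyclic step would make two C–O bonds, place the alkene and guarantee the cis-1,4 relation of the C1 and C4 hydroxyls. Both benzoates are already present, so there is no protecting-group endgame; in this respect it is better than the chosen plan, which ends with an acidic deprotection.
- Against it here: A3 already contains C2, C3 and the whole skeleton, so the construction of the ring and of the C1–C7 bond is postponed, not solved. A3 is a 5,6-dioxygenated cyclohexa-1,3-diene and is expected to aromatise readily. The oxidant must add syn to the C2 hydroxyl but anti to the C3 ester, two groups on opposite faces, so no single element dictates the face. A4 has a bridgehead hydrogen at C4 and is open to Kornblum–DeLaMare rearrangement under base.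
- Structure: both plans use a [4+2] step, but the chosen one forms C–C bonds and the ring, while this one only adds heteroatoms to a ring that must come from elsewhere.
- Mechanism: equal in stereospecificity, weaker in face control.
- Step economy: shorter after the key step (better), but not overall once the synthesis of A3 is counted.

Alternative 3: The cut is at the ring bond C5–C6, opening the carbocycle to a hexose. The forward key step would be the enzymatic carbocyclisation of D-glucose 6-phosphate A5 (oxidation, phosphate elimination, reduction, intramolecular aldol closure) to 2-deoxy-scyllo-inosose A6. Its ketone carbon maps to C1, its methylene to C6 and its four carbinols to C2–C5.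
- In its favour: C2, C3 and C4 of 18 would arrive in one step with the correct all-trans relative and absolute configuration from a very cheap chiral feedstock. The ketone is a handle for adding C7, and the C5 hydroxyl, β to the ketone, is a handle for the C5=C6 alkene. In stereocentres per step (three against two) and in feedstock cost this is better than the chosen key step.
- Against it here: C7 is missing, and the tertiary carbinol would have to be made by a substrate-controlled 1,2-addition of a hydroxymethyl anion equivalent. Of three similar trans secondary hydroxyls only the central one, O3, is to be acylated, the hardest pattern for protecting-group chemistry. A6 is a β-hydroxy ketone prone to dehydration and aromatisation, and enzyme, cofactor and phosphorylated substrate are required.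
- Structure: the two plans are complementary; the alternative secures C2–C4 but not C1/C7, the chosen plan secures C1, C2 and C7 and adds C3/C4 by stereospecific epoxide chemistry.
- Mechanism: an enzymatic aldol closure with control from the sugar against a pericyclic closure with auxiliary control; equal for the ring-forming event, less secure at the quaternary centre.
- Step economy: probably no shorter once the differentiation of O2, O3 and O4 is counted.

Key step: step 4

Remark: locants C1–C7 are those of 18 throughout and β is the ring face carrying the C1 hydroxyl. Re-derivation of the configurations confirms that the (2S) acetal from (S)-lactic acid, attacked anti to tert-butyl in the carbonyl-exo mode, gives the required (1S,2S) arrangement, so no structure needs correcting. Commercial buta-1,3-dien-1-yl acetate is assumed to be an E/Z mixture of which only the E isomer 6 reacts, so it is used in excess.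

## Steps

Step 1
Reactants: 1 (S)-lactic acid; 2 pivalaldehyde (2,2-dimethylpropanal)
Product: 3 (2S,5S)-2-tert-butyl-5-methyl-1,3-dioxolan-4-one (cis acetal)
Conditions: TsOH·H2O (cat.), pentane, reflux, Dean–Stark; recrystallisation from pentane, −78 °C
Reagents that add atoms: none
Why: Acid-catalysed acetalisation of the α-hydroxy acid with azeotropic removal of water; the acetal carbon equilibrates so that tert-butyl sits cis to methyl in the major, crystalline diastereomer, which copies the lactic acid stereocentre onto the acetal carbon.

Step 2
Reactants: 3 (2S,5S)-2-tert-butyl-5-methyl-1,3-dioxolan-4-one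
Product: 4 (2R,5R)-5-bromo-2-tert-butyl-5-methyl-1,3-dioxolan-4-one
Conditions: NBS, AIBN (cat.), PhCF3, 80 °C
Reagents that add atoms: N-bromosuccinimide, O=C1CCC(=O)N1Br
Why: Wohl–Ziegler-type radical bromination at C5, where hydrogen abstraction gives a tertiary radical flanked by the ring oxygen and the carbonyl; bromine should enter anti to tert-butyl, but this centre is erased in step 3 and its configuration does not matter.

Step 3
Reactants: 4 (2R,5R)-5-bromo-2-tert-butyl-5-methyl-1,3-dioxolan-4-one
Product: 5 (2S)-2-tert-butyl-5-methylene-1,3-dioxolan-4-one
Conditions: Et3N, Et2O, 0 °C to rt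
Reagents that add atoms: none
Why: E2 dehydrobromination of a tertiary α-bromo lactone toward the methyl group, the only source of β-hydrogens, gives the exocyclic 2-oxyacrylate; the acetal stereocentre is untouched and is now the sole element of chirality.

Step 4
Reactants: 5 (2S)-2-tert-butyl-5-methylene-1,3-dioxolan-4-one; 6 (E)-buta-1,3-dien-1-yl acetate
Product: 7 (2S,5R,6S)-6-acetoxy-2-tert-butyl-1,3-dioxaspiro[4.5]dec-7-en-4-one (exo spiro adduct)
Conditions: 6 (3 equiv), BHT (cat.), PhMe, 100 °C, sealed tube
Reagents that add atoms: none
Why: The step is a concerted, asynchronous Diels–Alder reaction of normal electron demand between the HOMO of the 1-acyloxydiene and the LUMO of the 2-oxyacrylate; the closest known reaction type is the thermal exo-selective cycloaddition of chiral 5-methylene-1,3-dioxolan-4-ones with acyclic dienes. The cyclohexene ring is closed by suprafacial formation of C1–C2 and C5–C6 in one intermolecular [4+2] event, leaving C3=C4 and a spiro junction at C1. The ortho regiochemistry follows from the large HOMO coefficient at the unsubstituted diene terminus C5 meeting the large LUMO coefficient at the methylene carbon C6, so that the acetoxy-bearing C2 bonds to C1. C1 is controlled by the acetal stereocentre: the diene adds to the alkene face opposite tert-butyl, which for the (2S) acetal gives (5R) in 7, that is C1–O β and C7 α as in 18. C2 is controlled by topology: with the ring oxygen endo and the lactone carbonyl exo, the (E)-acetoxy group ends cis to the C1 oxygen, giving (6S). The step therefore needs ortho over meta orientation, carbonyl-exo over carbonyl-endo approach and attack anti to tert-butyl; these are secured by the acetoxy donor, by the dioxolanone (less dipole and steric repulsion between lactone carbonyl and diene in the exo mode) and by the tert-butyl group. The Z isomer of the diene cannot easily adopt the s-cis conformation and should remain unchanged, and BHT suppresses radical polymerisation of 5.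

Step 5
Reactants: 7 (2S,5R,6S)-6-acetoxy-2-tert-butyl-1,3-dioxaspiro[4.5]dec-7-en-4-one
Product: 8 (1S,2S)-1-(hydroxymethyl)cyclohex-3-ene-1,2-diol
Conditions: LiAlH4 (3 equiv), THF, 0 °C to rt; H2O/15% NaOH (aq)/H2O quench
Reagents that add atoms: none
Why: Hydride reduction of the acylal-type lactone takes C7 to the carbinol while the released hemiacetal collapses to pivalaldehyde (reduced further) and frees the C1 hydroxyl; the C2 acetate is cleaved in the same operation and no stereocentre is touched.

Step 6
Reactants: 8 (1S,2S)-1-(hydroxymethyl)cyclohex-3-ene-1,2-diol
Product: 9 [(1S,2S)-1,2-dihydroxycyclohex-3-en-1-yl]methyl benzoate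
Conditions: BzCl (1.05 equiv), 2,4,6-collidine, CH2Cl2, −78 to −20 °C
Reagents that add atoms: benzoyl chloride, O=C(Cl)c1ccccc1
Why: Kinetically selective O-acylation; the primary C7 hydroxyl should react much faster than the hindered secondary allylic C2 hydroxyl or the tertiary C1 hydroxyl under these mild conditions.

Step 7
Reactants: 9 [(1S,2S)-1,2-dihydroxycyclohex-3-en-1-yl]methyl benzoate
Product: 10 [(3aS,7aS)-2,2-dimethyl-3a,4,5,7a-tetrahydro-1,3-benzodioxol-3a-yl]methyl benzoate (C1,C2-acetonide, C3=C4 alkene)
Conditions: 2,2-dimethoxypropane, PPTS (cat.), acetone, rt
Reagents that add atoms: 2,2-dimethoxypropane, COC(C)(C)OC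
Why: Acid-catalysed transacetalisation; the only diol left is the cis C1/C2 pair, which closes a cis-fused dioxolane that protects both hydroxyls and shields the β face.

Step 8
Reactants: 10 [(3aS,7aS)-2,2-dimethyl-3a,4,5,7a-tetrahydro-1,3-benzodioxol-3a-yl]methyl benzoate
Product: 11 [(3aS,6S,7S,7aR)-6,7-dibromo-2,2-dimethylhexahydro-1,3-benzodioxol-3a-yl]methyl benzoate (3α,4β-dibromide)
Conditions: Br2 (1.05 equiv), CH2Cl2, −78 °C
Reagents that add atoms: bromine, BrBr
Why: Anti addition of bromine through a bromonium ion on the α face, opposite the acetonide, opened by bromide at C4, the carbon remote from the deactivating C2 oxygen; the two new centres are temporary.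

Step 9
Reactants: 11 [(3aS,6S,7S,7aR)-6,7-dibromo-2,2-dimethylhexahydro-1,3-benzodioxol-3a-yl]methyl benzoate
Product: 13 [(3aS,7aS)-2,2-dimethyl-3a,7a-dihydro-1,3-benzodioxol-3a-yl]methyl benzoate (3,5-diene acetonide), via allylic bromide 12 (not isolated)
Conditions: DBU (4 equiv), PhMe, 90 °C
Reagents that add atoms: none
Why: Double dehydrobromination: anti E2 of C4–Br with C5–H gives the 3α-bromo-4-ene, and 1,4-elimination of C3–Br with C6–H (or E2 of its allylic isomer) then gives the 3,5-diene; elimination toward C2 is disfavoured because C2–H is cis to C3–Br and the product would be a strained enol ether at the ring fusion.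

Step 10
Reactants: 13 [(3aS,7aS)-2,2-dimethyl-3a,7a-dihydro-1,3-benzodioxol-3a-yl]methyl benzoate
Product: 14 [(1S,2S,3R,4R)-3,4-epoxy-1,2-(isopropylidenedioxy)cyclohex-5-en-1-yl]methyl benzoate (3α,4α-epoxide)
Conditions: mCPBA (1.05 equiv), NaHCO3, CH2Cl2, 0 °C
Reagents that add atoms: 3-chloroperoxybenzoic acid, O=C(OO)c1cccc(Cl)c1
Why: Prilezhaev epoxidation of the less hindered C3=C4 alkene (C5=C6 abuts the quaternary C1 and its α-oriented CH2OBz group) from the α face, opposite the acetonide, which places the C3 oxygen α; the buffer prevents acid opening of the vinyl epoxide.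

Step 11
Reactants: 14 [(1S,2S,3R,4R)-3,4-epoxy-1,2-(isopropylidenedioxy)cyclohex-5-en-1-yl]methyl benzoate
Product: 15 [(1S,2S,3R,4S)-3-hydroxy-1,2-(isopropylidenedioxy)-4-(4-methoxybenzyloxy)cyclohex-5-en-1-yl]methyl benzoate
Conditions: 4-methoxybenzyl alcohol (5 equiv), BF3·OEt2 (0.2 equiv), CH2Cl2, −40 °C
Reagents that add atoms: 4-methoxybenzyl alcohol, COc1ccc(CO)cc1
Why: Lewis-acid-catalysed alcoholysis of a vinyl epoxide; the alcohol attacks the allylic carbon C4 with inversion (C4–O β) and the epoxide oxygen is left as the free 3α hydroxyl, while attack at C3 is deactivated by the C2 oxygen and conjugate attack at C6 is blocked by quaternary C1.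

Step 12
Reactants: 15 [(1S,2S,3R,4S)-3-hydroxy-1,2-(isopropylidenedioxy)-4-(4-methoxybenzyloxy)cyclohex-5-en-1-yl]methyl benzoate
Product: 16 [(1S,2S,3R,4S)-3-(benzoyloxy)-1,2-(isopropylidenedioxy)-4-(4-methoxybenzyloxy)cyclohex-5-en-1-yl]methyl benzoate
Conditions: BzCl, pyridine, DMAP (cat.), CH2Cl2, 0 °C to rt
Reagents that add atoms: benzoyl chloride, O=C(Cl)c1ccccc1
Why: DMAP-catalysed acylation of the only free hydroxyl; no stereocentre is involved and no competing hydroxyl is present.

Step 13
Reactants: 16 [(1S,2S,3R,4S)-3-(benzoyloxy)-1,2-(isopropylidenedioxy)-4-(4-methoxybenzyloxy)cyclohex-5-en-1-yl]methyl benzoate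
Product: 18 [(1S,2S,3R,4S)-3-(benzoyloxy)-1,2,4-trihydroxycyclohex-5-en-1-yl]methyl benzoate (target), via acetonide alcohol 17 (not isolated)
Conditions: TFA, anisole, CH2Cl2, 0 °C; then H2O, 0 °C to rt
Reagents that add atoms: none
Why: Acidolysis of the 4-methoxybenzyl ether (cation trapped by anisole) followed by hydrolysis of the acetonide once water is added; both cleavages occur at the protecting-group carbon, so C1, C2 and C4 keep their configuration and the benzoates should survive cold aqueous acid.

## Compound list

1 | (S)-lactic acid | C[C@H](O)C(=O)O | starting material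
2 | pivalaldehyde | CC(C)(C)C=O | starting material
3 | (2S,5S)-2-tert-butyl-5-methyl-1,3-dioxolan-4-one | O=C1O[C@@H](C(C)(C)C)O[C@H]1C | intermediate
4 | (2R,5R)-5-bromo-2-tert-butyl-5-methyl-1,3-dioxolan-4-one | O=C1O[C@@H](C(C)(C)C)O[C@]1(C)Br | intermediate
5 | (2S)-2-tert-butyl-5-methylene-1,3-dioxolan-4-one | O=C1O[C@@H](C(C)(C)C)OC1=C | intermediate
6 | (E)-buta-1,3-dien-1-yl acetate | CC(=O)O/C=C/C=C | starting material
7 | (2S,5R,6S)-6-acetoxy-2-tert-butyl-1,3-dioxaspiro[4.5]dec-7-en-4-one | O=C1O[C@@H](C(C)(C)C)O[C@@]12CCC=C[C@@H]2OC(C)=O | intermediate
8 | (1S,2S)-1-(hydroxymethyl)cyclohex-3-ene-1,2-diol | OC[C@@]1(O)CCC=C[C@@H]1O | intermediate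
9 | [(1S,2S)-1,2-dihydroxycyclohex-3-en-1-yl]methyl benzoate | O=C(OC[C@@]1(O)CCC=C[C@@H]1O)c1ccccc1 | intermediate
10 | [(3aS,7aS)-2,2-dimethyl-3a,4,5,7a-tetrahydro-1,3-benzodioxol-3a-yl]methyl benzoate | O=C(OC[C@@]12CCC=C[C@@H]1OC(C)(C)O2)c1ccccc1 | intermediate
11 | [(3aS,6S,7S,7aR)-6,7-dibromo-2,2-dimethylhexahydro-1,3-benzodioxol-3a-yl]methyl benzoate (3α,4β-dibromide) | O=C(OC[C@@]12CC[C@H](Br)[C@@H](Br)[C@@H]1OC(C)(C)O2)c1ccccc1 | intermediate
12 | [(3aS,7R,7aR)-7-bromo-2,2-dimethyl-3a,4,7,7a-tetrahydro-1,3-benzodioxol-3a-yl]methyl benzoate (3α-bromo-4-ene) | O=C(OC[C@@]12CC=C[C@@H](Br)[C@@H]1OC(C)(C)O2)c1ccccc1 | intermediate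
13 | [(3aS,7aS)-2,2-dimethyl-3a,7a-dihydro-1,3-benzodioxol-3a-yl]methyl benzoate | O=C(OC[C@@]12C=CC=C[C@@H]1OC(C)(C)O2)c1ccccc1 | intermediate
14 | [(1S,2S,3R,4R)-3,4-epoxy-1,2-(isopropylidenedioxy)cyclohex-5-en-1-yl]methyl benzoate | O=C(OC[C@@]12C=C[C@H]3O[C@H]3[C@@H]1OC(C)(C)O2)c1ccccc1 | intermediate
15 | [(1S,2S,3R,4S)-3-hydroxy-1,2-(isopropylidenedioxy)-4-(4-methoxybenzyloxy)cyclohex-5-en-1-yl]methyl benzoate | O=C(OC[C@@]12C=C[C@H](OCc3ccc(OC)cc3)[C@@H](O)[C@@H]1OC(C)(C)O2)c1ccccc1 | intermediate
16 | [(1S,2S,3R,4S)-3-(benzoyloxy)-1,2-(isopropylidenedioxy)-4-(4-methoxybenzyloxy)cyclohex-5-en-1-yl]methyl benzoate | O=C(OC[C@@]12C=C[C@H](OCc3ccc(OC)cc3)[C@@H](OC(=O)c3ccccc3)[C@@H]1OC(C)(C)O2)c1ccccc1 | intermediate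
17 | [(1S,2S,3R,4S)-3-(benzoyloxy)-4-hydroxy-1,2-(isopropylidenedioxy)cyclohex-5-en-1-yl]methyl benzoate | O=C(OC[C@@]12C=C[C@H](O)[C@@H](OC(=O)c3ccccc3)[C@@H]1OC(C)(C)O2)c1ccccc1 | intermediate
18 | [(1S,2S,3R,4S)-3-(benzoyloxy)-1,2,4-trihydroxycyclohex-5-en-1-yl]methyl benzoate | O=C(OC[C@@]1(O)C=C[C@H](O)[C@@H](OC(=O)c2ccccc2)[C@@H]1O)c1ccccc1 | target

## Step count and least certain steps

Total step count: 13. Longest linear sequence: 13 steps (1 to 18); the diene 6 is purchased.

Step 4 (key step). The most likely failure is a sluggish cycloaddition with competing thermal polymerisation of 5 and erosion of exo and ortho selectivity. The acetoxy diene is only a moderate donor, its Z isomer is inert, and the temperature needed is high. The fallback sets out from 5 and uses a stronger donor diene at lower temperature (PhMe, 60–70 °C): commercial (E)-(buta-1,3-dien-1-yloxy)trimethylsilane F1 would give the silyl ether adduct (2S,5R,6S)-2-tert-butyl-6-(trimethylsilyloxy)-1,3-dioxaspiro[4.5]dec-7-en-4-one F2. Reduction with LiAlH4 would give (1S,2S)-1-(hydroxymethyl)-2-(trimethylsilyloxy)cyclohex-3-en-1-ol F3, and K2CO3 in methanol would remove the silyl group, returning to the route at 8.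

Step 9. The most likely failure is loss of regiocontrol in the second dehydrobromination: proton removal at C2 or substitution of the allylic bromide by the amidine, because the required 1,4-elimination competes with these pathways. The fallback sets out from 10 and avoids the diene altogether.
- Epoxidation (mCPBA, NaHCO3) on the α face would give the 3α,4α-epoxide of 10, F4.
- Opening at C4 with phenylselenide (PhSeSePh, NaBH4, EtOH) would give the 3α-hydroxy-4β-phenylselanyl acetonide F5.
- Oxidation with H2O2 and selenoxide syn-elimination away from the carbinol carbon would give the 3α-hydroxy-4-ene acetonide F6.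
- Benzoylation (BzCl, pyridine, DMAP) would give the 3α-benzoyloxy-4-ene acetonide F7.
- A sensitised photooxygenation (O2, tetraphenylporphyrin, light, CH2Cl2, 0 °C; Schenck ene reaction) is expected to add oxygen to C4 anti to the benzoate and shift the alkene to C5=C6, giving the 4β-hydroperoxy-5-ene acetonide benzoate F8.
- Reduction with PPh3 comes back to the route at 17, which is then hydrolysed as in the second stage of step 13.

This detour also bypasses steps 10 to 12.

Step 11. The most likely failure is unselective or cationic epoxide opening (cis-1,2 or conjugate addition, self-condensation of the benzylic alcohol, acetal exchange), because the Lewis acid can ionise both the vinyl epoxide and the electron-rich alcohol. The fallback sets out from 14 and uses a carboxylic acid that needs no catalyst. Chloroacetic acid in CH2Cl2 at 0 °C would open the epoxide at C4 with inversion to give the 4β-chloroacetoxy-3α-hydroxy acetonide F9. Benzoylation (BzCl, pyridine, 0 °C) would give the 3α-benzoyloxy-4β-chloroacetoxy acetonide F10. Selective dechloroacetylation with thiourea and NaHCO3 in ethanol comes back to the route at 17.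

Step 13. The most likely failure is acid-induced ionisation at the allylic C4 or C1 carbinol with participation of a neighbouring benzoate, leading to epimerisation or acyl migration, because cleavage of the benzyl-type ether and of the acetonide both call for fairly strong acid. The fallback sets out from 16 and replaces acidolysis of the ether by oxidative debenzylation with DDQ in buffered wet CH2Cl2, which would allow 17 to be isolated (no new compound; entry F0). The acetonide would then be hydrolysed under much weaker acid (80% aqueous AcOH, 40 °C), coming back to the route at 18.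

## Further compounds

F1 | step 4 | (E)-(buta-1,3-dien-1-yloxy)trimethylsilane | C=C/C=C/O[Si](C)(C)C
F2 | step 4 | (2S,5R,6S)-2-tert-butyl-6-(trimethylsilyloxy)-1,3-dioxaspiro[4.5]dec-7-en-4-one | O=C1O[C@@H](C(C)(C)C)O[C@@]12CCC=C[C@@H]2O[Si](C)(C)C
F3 | step 4 | (1S,2S)-1-(hydroxymethyl)-2-(trimethylsilyloxy)cyclohex-3-en-1-ol | OC[C@@]1(O)CCC=C[C@@H]1O[Si](C)(C)C
F4 | step 9 | 3α,4α-epoxide of 10 | O=C(OC[C@@]12CC[C@H]3O[C@H]3[C@@H]1OC(C)(C)O2)c1ccccc1
F5 | step 9 | 3α-hydroxy-4β-phenylselanyl acetonide | O=C(OC[C@@]12CC[C@H]([Se]c3ccccc3)[C@@H](O)[C@@H]1OC(C)(C)O2)c1ccccc1
F6 | step 9 | 3α-hydroxy-4-ene acetonide | O=C(OC[C@@]12CC=C[C@@H](O)[C@@H]1OC(C)(C)O2)c1ccccc1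
F7 | step 9 | 3α-benzoyloxy-4-ene acetonide | O=C(OC[C@@]12CC=C[C@@H](OC(=O)c3ccccc3)[C@@H]1OC(C)(C)O2)c1ccccc1
F8 | step 9 | 4β-hydroperoxy-5-ene acetonide benzoate | O=C(OC[C@@]12C=C[C@H](OO)[C@@H](OC(=O)c3ccccc3)[C@@H]1OC(C)(C)O2)c1ccccc1
F9 | step 11 | 4β-chloroacetoxy-3α-hydroxy acetonide | O=C(OC[C@@]12C=C[C@H](OC(=O)CCl)[C@@H](O)[C@@H]1OC(C)(C)O2)c1ccccc1
F10 | step 11 | 3α-benzoyloxy-4β-chloroacetoxy acetonide | O=C(OC[C@@]12C=C[C@H](OC(=O)CCl)[C@@H](OC(=O)c3ccccc3)[C@@H]1OC(C)(C)O2)c1ccccc1
F0 | step 13 | none | none
A1 | alternative 1 | benzoic acid | OC(=O)c1ccccc1
A2 | alternative 1 | (1S,2R)-1,2-dihydroxycyclohexa-3,5-diene-1-carboxylic acid | OC(=O)[C@@]1(O)[C@H](O)C=CC=C1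
A3 | alternative 2 | [(5R,6R)-5-(benzoyloxy)-6-hydroxycyclohexa-1,3-dien-1-yl]methyl benzoate | O=C(OCC1=CC=C[C@@H](OC(=O)c2ccccc2)[C@@H]1O)c1ccccc1
A4 | alternative 2 | [8-(benzoyloxy)-7-hydroxy-2,3-dioxabicyclo[2.2.2]oct-5-en-1-yl]methyl benzoate, configured as in 18 | O=C(OC[C@@]1(OO2)C=C[C@H]2[C@@H](OC(=O)c3ccccc3)[C@@H]1O)c1ccccc1
A5 | alternative 3 | D-glucose 6-phosphate | O=C[C@H](O)[C@@H](O)[C@H](O)[C@H](O)COP(=O)(O)O
A6 | alternative 3 | 2-deoxy-scyllo-inosose, (2S,3R,4S,5R)-2,3,4,5-tetrahydroxycyclohexanone | O=C1C[C@@H](O)[C@H](O)[C@@H](O)[C@@H]1O
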